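**Compound numbers used throughout**

- Aryne branch: 1 5-methoxyresorcinol; 2 mono-MOM ether; 3 carbamate; 4–6 in-flask species of the silylation; 7 silyl carbamate; 8 silyl phenol (in flask); 9 silylaryl triflate.
- Acid branch: 10 kaempferol; 11 7,4'-di-O-benzylkaempferol; 12 4-fluorobenzaldehyde; 13 5-hydroxy aldehyde (in flask); 14 aldehyde; 15 β-keto ester; 16 (R)-hydroxy ester; 17 silyl ether ester; 18 acid.
- After union: 19 aryne (in flask); 20 insertion product; 21 hydroxy ketone; 22 protected (2S)-flavanone; 23 tri-O-benzyl flavanone; 24 target.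

## Analysis of the target

The target is an ether-linked biflavonoid. One half is a flavanone: rings A and C form a 5-hydroxy-7-methoxychroman-4-one, and ring B is a para-phenylene at C2. The C4' oxygen of ring B is bonded to C3 of a kaempferol unit, a 5,7-dihydroxy-2-(4-hydroxyphenyl)chromen-4-one.

There is one stereocentre, C2 of the flavanone, and it is S. It is benzylic, carries the ring oxygen O1 and lies β to the C4 ketone, so base can erase it by retro-oxa-Michael opening to the 2'-hydroxychalcone and strong acid by ionisation.

The sensitive groups are four free phenols (two chelated to carbonyls), a single methyl ether that must end up on O7 of the flavanone only, the chromone of the kaempferol half (electrophilic at C2 and C4 towards hard nucleophiles) and the benzylic C2–O1 bond (hydrogenolysis).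

Two things make the synthesis hard. Ring A of the flavanone has three different oxygen functions (O1, 5-OH, 7-OMe) around the acyl-bearing C4a, which Friedel–Crafts or Hoesch acylation of an unsymmetrical 1,3,5-trioxygenated benzene cannot place regioselectively. The kaempferol 3-OH that forms the diaryl ether is neither the most nor the least reactive of its four hydroxyls.

The strategy rests on the ortho relationship in ring A. C8a bears O1, its neighbour C4a bears the C4 acyl carbon, and the next carbon C5 bears oxygen. This is the pattern that results when a carboxylic acid adds across a 3-alkoxybenzyne, so C8a–O1 and C4a–C4 can be made together from a chiral 3-hydroxy-3-arylpropanoic acid that already holds C2, C3 and C4.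

## Retrosynthetic reasoning

**Protecting groups (24 ⇐ 23 ⇐ 22).** The three kaempferol phenols are carried as benzyl ethers and O5 of the flavanone as a methoxymethyl ether. Benzyl ethers come off last under neutral hydrogenolysis, which does not touch a base-labile flavanone centre. The acetal on O5 is peri to the C4 carbonyl and is cleaved by mild protic acid before that. It is also the group that steers the metalation and the aryne addition earlier on.

**O1–C2 (22 ⇐ 21 ⇐ 20).** Ring C is opened at the C2–O1 bond and not at a C–C bond. C2 can then be brought in as a secondary benzylic carbinol of R configuration and converted to 2S by an intramolecular Mitsunobu displacement by the ortho-phenol. The forward step must close a six-membered ring with clean inversion and without elimination to the chalcone. The carbinol of 21 is unmasked from the silyl ether 20.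

**C8a–O1 and C4a–C4 (20 ⇐ 18 + 19, with 19 from 9).** Both bonds joining ring A to the three-carbon chain are cut at once. The ortho-hydroxyaryl ketone 20 is the formal insertion product of aryne 19 into the C–O bond of acid 18. The cut is made here because it removes the regiochemical problem of ring A. The alkoxy group next to the triple bond of 19 decides where the carboxylate oxygen adds, and the ketone therefore ends up between the phenol and the protected O5 with the methoxy group para to it. No ring is formed and the carbinol centre is a spectator. The forward step needs regioselective addition and acyl transfer that outruns protonation.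

**Aryne precursor (9 ⇐ 7 ⇐ 3 ⇐ 2 ⇐ 1).** Aryne 19 is released from the ortho-silylaryl triflate 9. The triflate oxygen and the acetal oxygen of 9 are the two hydroxyls of 1, and silicon sits on the carbon between them. One hydroxyl of 1 is protected (2) and the other is turned into a carbamate (3). The carbamate and the acetal together direct lithiation to the carbon between them (7). The carbamate is then exchanged for triflate through phenol 8 in one pot.

**Acid (18 ⇐ 17 ⇐ 16 ⇐ 15 ⇐ 14).** The acid comes from ester 17 by saponification and 17 from carbinol 16 by silylation. The stereocentre of 16 is set by asymmetric hydrogenation of β-keto ester 15, a reaction whose facial sense is predictable. Keto ester 15 is the two-carbon homologue of aldehyde 14.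

**Diaryl ether and kaempferol protection (14 ⇐ 13 ⇐ 11 + 12; 11 ⇐ 10).** The aryl ether is cut at the O–C4' bond, which an SNAr reaction of the kaempferol 3-oxide on the para-formyl-activated fluoride 12 can form. Direct benzylation of 10 cannot leave O3 free while covering O5, because O5 is the least reactive hydroxyl. Benzylation is therefore stopped at the 7,4'-diether 11, the 3-OH is arylated (13), and the chelated 5-OH is benzylated afterwards in the same pot (14).

## Alternatives that were turned down

**Alternative 1: C–H annulation of a salicylaldehyde with an aryl ynol ether.**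
- Disconnection: the chromone ring of the kaempferol half at C3–C4 and O1–C2.
- Forward key step: 2-hydroxy-4,6-bis(benzyloxy)benzaldehyde (A2) and the aryl alkynyl ether 1-(benzyloxy)-4-[(4-bromophenoxy)ethynyl]benzene (A3) would be coupled with [Cp*RhCl2]2 and Cu(OAc)2 as oxidant. Aldehyde C–H activation, alkyne insertion and C–O reductive elimination would give the 3-aryloxyflavone A1.
- For it: two ring bonds form in one step. The 3-aryloxy group arrives with the alkyne, so no flavonol hydroxyl has to be arylated. The 5,7,4'-tribenzyl pattern is built in without selective protection of kaempferol. On this last point it is stronger than the chosen route, whose steps 5 and 6 depend on reactivity differences between hydroxyls.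
- Against it: it builds a half that can be bought. The ynol ether A3 is a labile compound that needs several steps. The insertion regiochemistry of an unsymmetrical, polarised ynol ether into the acyl–rhodium bond is not secured by the substrate. The aldehyde of A2 is flanked by a benzyloxy group.
- Comparison: after A1 the aryl bromide still has to be turned into the whole flavanone half, stereocentre and ring A pattern included, so the two real problems remain and the route is longer. The chosen strategy spends its key step on ring A of the flavanone, where the regiochemical difficulty lies.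

**Alternative 2: dialkoxyaryne insertion at the kaempferol benzo ring.**
- Disconnection: O1–C8a and C4a–C4 of the kaempferol half.
- Forward key step: the silylaryl triflate A6, 3,5-bis(methoxymethoxy)-2-(trimethylsilyl)phenyl triflate, would release a symmetrical aryne with CsF. The aryne would insert into the C–O bond of the (Z)-2-aryloxy-3-arylacrylic acid A5 to give the α-aryloxy-2'-hydroxychalcone A4.
- For it: it uses the same insertion chemistry. The aryne precursor A6 has two identical acetal groups, so its synthesis has no site-selectivity question. The acid A5 has no β-leaving group and no stereocentre to lose under hot fluoride. On both points it is stronger than the chosen key step.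
- Against it: it again makes the commercial half. A4 is not yet a chromone and needs an oxidative cyclisation. A5 has to be prepared with defined alkene geometry.
- Comparison: the bromide then has to be taken on to the flavanone, so the stereocentre and the unsymmetrical ring A are still unsolved. The chosen strategy uses the insertion once, on the ring where no commercial building block holds the pattern.

**Alternative 3: enantioselective carbenoid C–H insertion forming C2–C3.**
- Disconnection: C2–C3 of the flavanone.
- Forward key step: the ring A diazoketone A8, which carries the kaempferol-bearing benzyl ether ortho to the diazoacetyl group, would be treated with a chiral dirhodium tetracarboxylate such as Rh2(PTTL)4 (the enantiomer that furnishes the 2S product). The carbenoid carbon would insert into a benzylic C–H bond of the ether, closing ring C and setting 2S in the 5-O-silyl tri-O-benzyl flavanone A7.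
- For it: ring C and the stereocentre are made in one catalytic step late in the route, with no carbinol protection, deprotection or Mitsunobu closure. In step economy around the stereocentre it is stronger than the chosen route.
- Against it: the insertion must form a six-membered ring. The ether oxygen can instead attack the carbenoid to give an oxonium ylide that rearranges by a 1,2-benzyl shift to a benzofuranone. The electron-rich arenes can also be cyclopropanated. Enantiocontrol with so large an aryl group on the reacting carbon is not secured by anything in the substrate. A8 also needs a ring A with three differentiated oxygens and a hindered 2,6-dioxygenated aryl diazoketone, so the regiochemical problem of ring A is only moved.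
- Comparison: the chosen strategy sets the centre by hydrogenation of a β-keto ester and transfers it by inversion, and it solves ring A in the same step that joins the fragments.

Key step: step 11

## Route

Remark on names: "tri-O-benzylkaempferol-3-yloxy" stands for 5,7-bis(benzyloxy)-2-[4-(benzyloxy)phenyl]-4-oxo-4H-chromen-3-yloxy.

Step 1
Reactants: 1 5-methoxyresorcinol
Product: 2 3-methoxy-5-(methoxymethoxy)phenol
Conditions: MOMCl (1.0 equiv), iPr2NEt, CH2Cl2, 0 °C → rt
Reagents that add atoms: chloromethyl methyl ether, COCCl
Why: O-alkylation of one of two equivalent phenols with an α-chloro ether; with one equivalent the mono-ether should be the main product, and recovered diol and bis-ether can be recycled. The acetal is chosen because it is a stronger ortho-director than methoxy in step 3 and is acid-labile next to a carbonyl in step 14.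

Step 2
Reactants: 2 3-methoxy-5-(methoxymethoxy)phenol
Product: 3 3-methoxy-5-(methoxymethoxy)phenyl N-isopropylcarbamate
Conditions: iPrNCO, Et3N (cat.), CH2Cl2, rt
Reagents that add atoms: isopropyl isocyanate, CC(C)N=C=O
Why: Base-catalysed addition of the phenol to the isocyanate gives the O-aryl carbamate, which is the directing group for metalation and can later be cleaved under non-acidic conditions.

Step 3
Reactants: 3 3-methoxy-5-(methoxymethoxy)phenyl N-isopropylcarbamate
Product: 7 5-methoxy-3-(methoxymethoxy)-2-(trimethylsilyl)phenyl N-isopropylcarbamate, via N-silyl carbamate 4 (not isolated), via ortho-lithiated N-silyl carbamate 5 (not isolated), via N-silyl C-silyl carbamate 6 (not isolated)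
Conditions: TBSOTf, TMEDA, Et2O, 0 °C → rt; n-BuLi, TMEDA, −78 °C; TMSCl, −78 °C → rt; aq. NaHSO4
Reagents that add atoms: chlorotrimethylsilane, C[Si](C)(C)Cl (tert-butyldimethylsilyl triflate, CC(C)(C)[Si](C)(C)OS(=O)(=O)C(F)(F)F, supplies the N-silyl group of 4–6 only)
Why: Directed ortho-metalation: N-silylation masks the carbamate NH, and lithiation should then occur at the carbon flanked by the carbamate and the chelating acetal oxygen rather than at the one flanked by carbamate and methoxy. The aryllithium is trapped by TMSCl and the N–Si bond is hydrolysed on mildly acidic work-up.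

Step 4
Reactants: 7 5-methoxy-3-(methoxymethoxy)-2-(trimethylsilyl)phenyl N-isopropylcarbamate
Product: 9 5-methoxy-3-(methoxymethoxy)-2-(trimethylsilyl)phenyl trifluoromethanesulfonate, via silyl phenol 8 (not isolated)
Conditions: DBU, Et2NH, MeCN, 40 °C; then PhNTf2, rt
Reagents that add atoms: N-phenylbis(trifluoromethanesulfonimide), O=S(=O)(N(c1ccccc1)S(=O)(=O)C(F)(F)F)C(F)(F)F
Why: DBU removes the carbamate NH proton and E1cB loss of isopropyl isocyanate (scavenged by Et2NH as a urea) frees the phenoxide, which is triflated in the same pot. The conditions stay basic, which protects the electron-rich arylsilane from protodesilylation.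

Step 5
Reactants: 10 kaempferol
Product: 11 7,4'-di-O-benzylkaempferol
Conditions: BnBr (2.1 equiv), K2CO3, DMF, 0 °C → rt
Reagents that add atoms: benzyl bromide, BrCc1ccccc1
Why: Williamson etherification follows phenol acidity: the 7-OH and 4'-OH react first, the 3-OH next and the chelated 5-OH last, so two equivalents at low temperature should give mainly the 7,4'-diether with O3 free.

Step 6
Reactants: 11 7,4'-di-O-benzylkaempferol; 12 4-fluorobenzaldehyde
Product: 14 4-(tri-O-benzylkaempferol-3-yloxy)benzaldehyde, via 5-hydroxy aldehyde 13 (not isolated)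
Conditions: K2CO3, DMF, 110 °C, Ar; then BnBr, 80 °C
Reagents that add atoms: benzyl bromide, BrCc1ccccc1
Why: SNAr: the 3-oxide, more acidic and less chelated than the 5-OH, adds to the para-formyl-activated fluoride and fluoride leaves from the Meisenheimer adduct. The remaining 5-OH is then benzylated under more forcing conditions in the same pot, so that no free phenol is left to trap the aryne in step 11.

Step 7
Reactants: 14 4-(tri-O-benzylkaempferol-3-yloxy)benzaldehyde
Product: 15 ethyl 3-oxo-3-[4-(tri-O-benzylkaempferol-3-yloxy)phenyl]propanoate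
Conditions: N2CHCO2Et, SnCl2 (20 mol %), CH2Cl2, rt
Reagents that add atoms: ethyl diazoacetate, CCOC(=O)C=[N+]=[N-]
Why: Roskamp homologation: Lewis-acid-promoted addition of the diazo ester to the aldehyde, then 1,2-hydride shift with loss of N2, gives the β-keto ester; the chromone carbonyl, benzyl ethers and diaryl ether are inert under these near-neutral conditions.

Step 8
Reactants: 15 ethyl 3-oxo-3-[4-(tri-O-benzylkaempferol-3-yloxy)phenyl]propanoate
Product: 16 ethyl (R)-3-hydroxy-3-[4-(tri-O-benzylkaempferol-3-yloxy)phenyl]propanoate
Conditions: H2 (50 atm), [RuCl(p-cymene)((S)-BINAP)]Cl (1 mol %), EtOH/CH2Cl2, 50 °C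
Reagents that add atoms: none
Why: Noyori asymmetric hydrogenation of a β-keto ester chelated to divalent ruthenium. (S)-BINAP delivers hydride to the face that gives (S)-3-hydroxybutanoate from acetoacetate, and because aryl outranks CH2CO2Et the same face gives the 3R carbinol here. Benzyl ethers and the tetrasubstituted chromone alkene are not reduced by this catalyst.

Step 9
Reactants: 16 ethyl (R)-3-hydroxy-3-[4-(tri-O-benzylkaempferol-3-yloxy)phenyl]propanoate
Product: 17 ethyl (R)-3-(triisopropylsilyloxy)-3-[4-(tri-O-benzylkaempferol-3-yloxy)phenyl]propanoate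
Conditions: TIPSOTf, 2,6-lutidine, CH2Cl2, 0 °C → rt
Reagents that add atoms: triisopropylsilyl triflate, CC(C)[Si](OS(=O)(=O)C(F)(F)F)(C(C)C)C(C)C
Why: Silylation of the secondary benzylic alcohol with a silyl triflate and a hindered base; the bulky triisopropylsilyl group is chosen to survive hydroxide in step 10 and hot fluoride in step 11.

Step 10
Reactants: 17 ethyl (R)-3-(triisopropylsilyloxy)-3-[4-(tri-O-benzylkaempferol-3-yloxy)phenyl]propanoate
Product: 18 (R)-3-(triisopropylsilyloxy)-3-[4-(tri-O-benzylkaempferol-3-yloxy)phenyl]propanoic acid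
Conditions: LiOH, THF/MeOH/H2O, rt; then 1 M HCl to pH 4
Reagents that add atoms: lithium hydroxide, [Li+].[OH-]
Why: Saponification of the ethyl ester at room temperature; the silyloxy group is a poor leaving group, so β-elimination should not compete, and the chromone is stable to cold aqueous hydroxide.

Step 11
Reactants: 18 (R)-3-(triisopropylsilyloxy)-3-[4-(tri-O-benzylkaempferol-3-yloxy)phenyl]propanoic acid; 9 5-methoxy-3-(methoxymethoxy)-2-(trimethylsilyl)phenyl trifluoromethanesulfonate
Product: 20 (R)-1-[2-hydroxy-4-methoxy-6-(methoxymethoxy)phenyl]-3-(triisopropylsilyloxy)-3-[4-(tri-O-benzylkaempferol-3-yloxy)phenyl]propan-1-one, via 5-methoxy-3-(methoxymethoxy)benzyne 19 (not isolated)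
Conditions: CsF (4 equiv), 9 (1.5 equiv), THF, 125 °C, sealed tube
Reagents that add atoms: none
Why: CsF converts 18 into its caesium carboxylate and attacks silicon of 9, and loss of triflate releases aryne 19. The carboxylate oxygen adds to C1 of 19, the aryne carbon remote from the methoxymethoxy group, because the σ-withdrawing C3–O bond stabilises the aryl anion developing at C2 and distorts the aryne towards attack at C1; the 5-methoxy group, meta to C1, does not oppose this. The aryl anion then attacks the carbonyl of the aryl ester just formed, and the four-membered alkoxide opens by C–O cleavage to the ortho-acylphenoxide, so the aryne is inserted into the acid C–O bond with formation of C8a–O1 and C4a–C4. The closest known reaction type is this same fluoride-induced insertion of arynes, 3-alkoxyarynes included, into the C–O bond of aliphatic and aromatic carboxylic acids to give ortho-hydroxyaryl ketones. No ring is closed in the product and no stereocentre is formed; the carbinol carbon is β to the reacting carbonyl, takes no part and stays R. The step needs regioselective addition (secured by the 3-alkoxy group), acyl transfer faster than protonation of the aryl anion (favoured by the aprotic medium, the high temperature and the absence of free hydroxyl groups in 18) and survival of the β-silyloxy ketone (favoured by the bulk of the silyl group and by the product resting as its phenoxide, which disfavours enolisation and elimination).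

Step 12
Reactants: 20 (R)-1-[2-hydroxy-4-methoxy-6-(methoxymethoxy)phenyl]-3-(triisopropylsilyloxy)-3-[4-(tri-O-benzylkaempferol-3-yloxy)phenyl]propan-1-one
Product: 21 (R)-3-hydroxy-1-[2-hydroxy-4-methoxy-6-(methoxymethoxy)phenyl]-3-[4-(tri-O-benzylkaempferol-3-yloxy)phenyl]propan-1-one
Conditions: HF·pyridine, pyridine, THF, 0 °C → rt
Reagents that add atoms: none
Why: Fluoride-driven Si–O cleavage in a buffered, weakly acidic medium, which avoids the retro-aldol cleavage and E1cB dehydration that a basic fluoride source would promote in a β-hydroxy ketone; the acetal and the benzyl ethers are stable to it.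

Step 13
Reactants: 21 (R)-3-hydroxy-1-[2-hydroxy-4-methoxy-6-(methoxymethoxy)phenyl]-3-[4-(tri-O-benzylkaempferol-3-yloxy)phenyl]propan-1-one
Product: 22 (2S)-7-methoxy-5-(methoxymethoxy)-2-[4-(tri-O-benzylkaempferol-3-yloxy)phenyl]chroman-4-one
Conditions: PPh3, DIAD, THF, 0 °C
Reagents that add atoms: none
Why: Intramolecular Mitsunobu reaction: the benzylic hydroxyl is activated as an alkoxyphosphonium ion and displaced by the only free phenol (made more acidic by the ortho ketone) in a 6-exo-tet SN2 closure, so the R carbinol is inverted to 2S. The low temperature and the weakly donating, chromone-conjugated aryloxy substituent should hold back ionisation and elimination to the chalcone.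

Step 14
Reactants: 22 (2S)-7-methoxy-5-(methoxymethoxy)-2-[4-(tri-O-benzylkaempferol-3-yloxy)phenyl]chroman-4-one
Product: 23 (2S)-5-hydroxy-7-methoxy-2-[4-(tri-O-benzylkaempferol-3-yloxy)phenyl]chroman-4-one
Conditions: 3 M HCl (aq), MeOH/THF, 40 °C
Reagents that add atoms: none
Why: Acid-catalysed cleavage of the aryl methoxymethyl acetal, which is assisted by the peri carbonyl and gives the hydrogen-bonded 5-OH. Mild protic acid leaves the benzyl and diaryl ethers alone and should not open the flavanone, whose epimerisation runs mainly through base.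

Step 15
Reactants: 23 (2S)-5-hydroxy-7-methoxy-2-[4-(tri-O-benzylkaempferol-3-yloxy)phenyl]chroman-4-one
Product: 24 (2S)-5-hydroxy-2-{4-[5,7-dihydroxy-2-(4-hydroxyphenyl)-4-oxo-4H-chromen-3-yloxy]phenyl}-7-methoxychroman-4-one (target)
Conditions: H2 (1 atm), 10 % Pd/C, THF/MeOH, rt
Reagents that add atoms: none
Why: Hydrogenolysis of the three aryl benzyl ethers under neutral conditions, stopped after uptake of three equivalents. The tetrasubstituted chromone alkene, the diaryl ether and the flavanone ketone and C2–O1 bond react more slowly, and no base is present that could epimerise C2.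

## Compound list

1 | 5-methoxyresorcinol | COc1cc(O)cc(O)c1 | starting material
2 | 3-methoxy-5-(methoxymethoxy)phenol | COCOc1cc(O)cc(OC)c1 | intermediate
3 | 3-methoxy-5-(methoxymethoxy)phenyl N-isopropylcarbamate | COCOc1cc(OC)cc(OC(=O)NC(C)C)c1 | intermediate
4 | 3-methoxy-5-(methoxymethoxy)phenyl N-(tert-butyldimethylsilyl)-N-isopropylcarbamate | COCOc1cc(OC)cc(OC(=O)N(C(C)C)[Si](C)(C)C(C)(C)C)c1 | intermediate (not isolated)
5 | 2-lithio derivative of 4 (lithium on the carbon between the carbamate and the acetal oxygen) | COCOc1cc(OC)cc(OC(=O)N(C(C)C)[Si](C)(C)C(C)(C)C)c1[Li] | intermediate (not isolated)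
6 | 5-methoxy-3-(methoxymethoxy)-2-(trimethylsilyl)phenyl N-(tert-butyldimethylsilyl)-N-isopropylcarbamate | COCOc1cc(OC)cc(OC(=O)N(C(C)C)[Si](C)(C)C(C)(C)C)c1[Si](C)(C)C | intermediate (not isolated)
7 | 5-methoxy-3-(methoxymethoxy)-2-(trimethylsilyl)phenyl N-isopropylcarbamate | COCOc1cc(OC)cc(OC(=O)NC(C)C)c1[Si](C)(C)C | intermediate
8 | 5-methoxy-3-(methoxymethoxy)-2-(trimethylsilyl)phenol | COCOc1cc(OC)cc(O)c1[Si](C)(C)C | intermediate (not isolated)
9 | 5-methoxy-3-(methoxymethoxy)-2-(trimethylsilyl)phenyl trifluoromethanesulfonate | COCOc1cc(OC)cc(OS(=O)(=O)C(F)(F)F)c1[Si](C)(C)C | intermediate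
10 | kaempferol | O=c1c(O)c(-c2ccc(O)cc2)oc2cc(O)cc(O)c12 | starting material
11 | 7,4'-di-O-benzylkaempferol | O=c1c(O)c(-c2ccc(OCc3ccccc3)cc2)oc2cc(OCc3ccccc3)cc(O)c12 | intermediate
12 | 4-fluorobenzaldehyde | O=Cc1ccc(F)cc1 | starting material
13 | 4-{[7-(benzyloxy)-2-[4-(benzyloxy)phenyl]-5-hydroxy-4-oxo-4H-chromen-3-yl]oxy}benzaldehyde | O=Cc1ccc(Oc2c(-c3ccc(OCc4ccccc4)cc3)oc3cc(OCc4ccccc4)cc(O)c3c2=O)cc1 | intermediate (not isolated)
14 | 4-{[5,7-bis(benzyloxy)-2-[4-(benzyloxy)phenyl]-4-oxo-4H-chromen-3-yl]oxy}benzaldehyde | O=Cc1ccc(Oc2c(-c3ccc(OCc4ccccc4)cc3)oc3cc(OCc4ccccc4)cc(OCc4ccccc4)c3c2=O)cc1 | intermediate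
15 | ethyl 3-oxo-3-[4-(tri-O-benzylkaempferol-3-yloxy)phenyl]propanoate | CCOC(=O)CC(=O)c1ccc(Oc2c(-c3ccc(OCc4ccccc4)cc3)oc3cc(OCc4ccccc4)cc(OCc4ccccc4)c3c2=O)cc1 | intermediate
16 | ethyl (R)-3-hydroxy-3-[4-(tri-O-benzylkaempferol-3-yloxy)phenyl]propanoate | CCOC(=O)C[C@@H](O)c1ccc(Oc2c(-c3ccc(OCc4ccccc4)cc3)oc3cc(OCc4ccccc4)cc(OCc4ccccc4)c3c2=O)cc1 | intermediate
17 | ethyl (R)-3-(triisopropylsilyloxy)-3-[4-(tri-O-benzylkaempferol-3-yloxy)phenyl]propanoate | CCOC(=O)C[C@@H](O[Si](C(C)C)(C(C)C)C(C)C)c1ccc(Oc2c(-c3ccc(OCc4ccccc4)cc3)oc3cc(OCc4ccccc4)cc(OCc4ccccc4)c3c2=O)cc1 | intermediate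
18 | (R)-3-(triisopropylsilyloxy)-3-[4-(tri-O-benzylkaempferol-3-yloxy)phenyl]propanoic acid | OC(=O)C[C@@H](O[Si](C(C)C)(C(C)C)C(C)C)c1ccc(Oc2c(-c3ccc(OCc4ccccc4)cc3)oc3cc(OCc4ccccc4)cc(OCc4ccccc4)c3c2=O)cc1 | intermediate
19 | 5-methoxy-3-(methoxymethoxy)benzyne (triple bond between C1 and C2) | COCOC1=CC(OC)=CC#C1 | intermediate (not isolated)
20 | (R)-1-[2-hydroxy-4-methoxy-6-(methoxymethoxy)phenyl]-3-(triisopropylsilyloxy)-3-[4-(tri-O-benzylkaempferol-3-yloxy)phenyl]propan-1-one | COCOc1cc(OC)cc(O)c1C(=O)C[C@@H](O[Si](C(C)C)(C(C)C)C(C)C)c1ccc(Oc2c(-c3ccc(OCc4ccccc4)cc3)oc3cc(OCc4ccccc4)cc(OCc4ccccc4)c3c2=O)cc1 | intermediate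
21 | (R)-3-hydroxy-1-[2-hydroxy-4-methoxy-6-(methoxymethoxy)phenyl]-3-[4-(tri-O-benzylkaempferol-3-yloxy)phenyl]propan-1-one | COCOc1cc(OC)cc(O)c1C(=O)C[C@@H](O)c1ccc(Oc2c(-c3ccc(OCc4ccccc4)cc3)oc3cc(OCc4ccccc4)cc(OCc4ccccc4)c3c2=O)cc1 | intermediate
22 | (2S)-7-methoxy-5-(methoxymethoxy)-2-[4-(tri-O-benzylkaempferol-3-yloxy)phenyl]chroman-4-one | COc1cc(OCOC)c2c(c1)O[C@H](c1ccc(Oc3c(-c4ccc(OCc5ccccc5)cc4)oc4cc(OCc5ccccc5)cc(OCc5ccccc5)c4c3=O)cc1)CC2=O | intermediate
23 | (2S)-5-hydroxy-7-methoxy-2-[4-(tri-O-benzylkaempferol-3-yloxy)phenyl]chroman-4-one | COc1cc(O)c2c(c1)O[C@H](c1ccc(Oc3c(-c4ccc(OCc5ccccc5)cc4)oc4cc(OCc5ccccc5)cc(OCc5ccccc5)c4c3=O)cc1)CC2=O | intermediate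
24 | (2S)-5-hydroxy-2-{4-[5,7-dihydroxy-2-(4-hydroxyphenyl)-4-oxo-4H-chromen-3-yloxy]phenyl}-7-methoxychroman-4-one | COc1cc(O)c2c(c1)O[C@H](c1ccc(Oc3c(-c4ccc(O)cc4)oc4cc(O)cc(O)c4c3=O)cc1)CC2=O | target

## Step count and least certain steps

Total: 15 steps. Longest linear sequence: 11 steps (10 → 24, steps 5 to 15). The aryne precursor branch is 4 steps (1 → 9) and joins at step 11.

**Step 11 (key step).**
- Most likely failure: protonation of the aryl anion before it reaches the ester carbonyl, which stops the sequence at the aryl ester. The anion is flanked by an acetal oxygen and must form a di-ortho-substituted ketone, so acyl transfer is hindered. Fluoride attack on the silyl ether, followed by retro-aldol cleavage or elimination, is the second risk.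
- Fallback: the aryl–acyl bond is made by organolithium acylation. Acid 18 is converted (MeNHOMe·HCl, EDC·HCl, iPr2NEt, CH2Cl2) into the Weinreb amide F1. In parallel, 1 is protected twice (MOMCl, NaH, DMF) to 1-methoxy-3,5-bis(methoxymethoxy)benzene F2. n-BuLi (THF, 0 °C) lithiates F2 between the two acetal oxygens to the aryllithium F3. Addition of F3 to F1 at −78 °C gives the 2,6-bis(methoxymethoxy)aryl ketone F4. Chelation-assisted cleavage of one of its two equivalent acetals (dilute HCl, MeOH/THF, 0 °C, stopped at mono-cleavage) returns to the route at 20.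

**Step 13.**
- Most likely failure: loss of stereochemical fidelity, either by ionisation of the activated benzylic carbinol or by base-induced elimination to the chalcone and non-selective re-addition.
- Fallback: stereospecific closure is given up. 21 is heated with NaOAc in EtOH. Dehydration gives the 2'-hydroxychalcone F5, which closes by oxa-Michael addition to the racemic flavanone F6. Preparative chromatography on a chiral stationary phase gives 22, and the unwanted 2R enantiomer is re-equilibrated through F5 with the same base and recycled.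

**Step 3.**
- Most likely failure: poor site selectivity of the lithiation, with metalation between the carbamate and the methoxy group competing with metalation between the carbamate and the acetal.
- Fallback: the site is fixed by symmetry. 1 is treated with two equivalents of iPrNCO to give the bis-carbamate F7. Double N-silylation, lithiation and TMSCl quench as in step 3 place silicon between the two carbamates, giving F8. DBU/Et2NH releases 5-methoxy-2-(trimethylsilyl)resorcinol F9. Mono-alkylation of one of its equivalent phenols (MOMCl, NaH) gives 8, which is triflated with PhNTf2 to 9.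

**Step 5.**
- Most likely failure: incomplete discrimination between the 4'-OH and the 3-OH, so that benzylation runs on to O3.
- Fallback: acetate exchange. 10 is peracetylated (Ac2O, pyridine) to kaempferol tetraacetate F10. BnBr, K2CO3 and KI in refluxing acetone replace only the acetates of the two most acidic phenols (O7 and O4') by benzyl, giving the 3,5-diacetate F11. Methanolysis (K2CO3, MeOH) returns to the route at 11.

**Step 6.**
- Most likely failure: slow substitution, because the 3-oxide is a hindered and weakly nucleophilic enolate-type oxygen, with degradation of the flavonolate on prolonged heating or competing arylation of O5.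
- Fallback: oxidative copper coupling in place of SNAr. 11 and 4-formylphenylboronic acid under Chan–Lam conditions (Cu(OAc)2, pyridine, 4 Å molecular sieves, CH2Cl2, air, rt) give 13, which is benzylated at O5 in a separate operation to 14. No compound outside the list is made (F0).

**Step 7.**
- Most likely failure: sluggish addition of the diazo ester to an aromatic aldehyde, and aryl migration competing with the hydride shift.
- Fallback: addition followed by oxidation. Reformatsky reaction of 14 (Zn, BrCH2CO2Et, THF, reflux) gives the racemic β-hydroxy ester F12, and Dess–Martin periodinane oxidises it to 15, where the route resumes.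

## Further compounds

F1 | step 11 | (R)-N-methoxy-N-methyl-3-(triisopropylsilyloxy)-3-[4-(tri-O-benzylkaempferol-3-yloxy)phenyl]propanamide | CON(C)C(=O)C[C@@H](O[Si](C(C)C)(C(C)C)C(C)C)c1ccc(Oc2c(-c3ccc(OCc4ccccc4)cc3)oc3cc(OCc4ccccc4)cc(OCc4ccccc4)c3c2=O)cc1
F2 | step 11 | 1-methoxy-3,5-bis(methoxymethoxy)benzene | COCOc1cc(OC)cc(OCOC)c1
F3 | step 11 | [4-methoxy-2,6-bis(methoxymethoxy)phenyl]lithium | [Li]c1c(OCOC)cc(OC)cc1OCOC
F4 | step 11 | (R)-1-[4-methoxy-2,6-bis(methoxymethoxy)phenyl]-3-(triisopropylsilyloxy)-3-[4-(tri-O-benzylkaempferol-3-yloxy)phenyl]propan-1-one | COCOc1cc(OC)cc(OCOC)c1C(=O)C[C@@H](O[Si](C(C)C)(C(C)C)C(C)C)c1ccc(Oc2c(-c3ccc(OCc4ccccc4)cc3)oc3cc(OCc4ccccc4)cc(OCc4ccccc4)c3c2=O)cc1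
F5 | step 13 | (E)-1-[2-hydroxy-4-methoxy-6-(methoxymethoxy)phenyl]-3-[4-(tri-O-benzylkaempferol-3-yloxy)phenyl]prop-2-en-1-one | COCOc1cc(OC)cc(O)c1C(=O)/C=C/c1ccc(Oc2c(-c3ccc(OCc4ccccc4)cc3)oc3cc(OCc4ccccc4)cc(OCc4ccccc4)c3c2=O)cc1
F6 | step 13 | racemic 7-methoxy-5-(methoxymethoxy)-2-[4-(tri-O-benzylkaempferol-3-yloxy)phenyl]chroman-4-one | COc1cc(OCOC)c2c(c1)OC(c1ccc(Oc3c(-c4ccc(OCc5ccccc5)cc4)oc4cc(OCc5ccccc5)cc(OCc5ccccc5)c4c3=O)cc1)CC2=O
F7 | step 3 | 5-methoxy-1,3-phenylene bis(N-isopropylcarbamate) | COc1cc(OC(=O)NC(C)C)cc(OC(=O)NC(C)C)c1
F8 | step 3 | 5-methoxy-2-(trimethylsilyl)-1,3-phenylene bis(N-isopropylcarbamate) | COc1cc(OC(=O)NC(C)C)c([Si](C)(C)C)c(OC(=O)NC(C)C)c1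
F9 | step 3 | 5-methoxy-2-(trimethylsilyl)benzene-1,3-diol | COc1cc(O)c([Si](C)(C)C)c(O)c1
F10 | step 5 | kaempferol 3,5,7,4'-tetraacetate | CC(=O)Oc1ccc(-c2oc3cc(OC(C)=O)cc(OC(C)=O)c3c(=O)c2OC(C)=O)cc1
F11 | step 5 | 3,5-di-O-acetyl-7,4'-di-O-benzylkaempferol | CC(=O)Oc1c(-c2ccc(OCc3ccccc3)cc2)oc2cc(OCc3ccccc3)cc(OC(C)=O)c2c1=O
F0 | step 6 | none | none
F12 | step 7 | racemic ethyl 3-hydroxy-3-[4-(tri-O-benzylkaempferol-3-yloxy)phenyl]propanoate | CCOC(=O)CC(O)c1ccc(Oc2c(-c3ccc(OCc4ccccc4)cc3)oc3cc(OCc4ccccc4)cc(OCc4ccccc4)c3c2=O)cc1
A1 | alternative 1 | 5,7-bis(benzyloxy)-2-[4-(benzyloxy)phenyl]-3-(4-bromophenoxy)chromen-4-one | O=c1c(Oc2ccc(Br)cc2)c(-c2ccc(OCc3ccccc3)cc2)oc2cc(OCc3ccccc3)cc(OCc3ccccc3)c12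
A2 | alternative 1 | 2-hydroxy-4,6-bis(benzyloxy)benzaldehyde | O=Cc1c(O)cc(OCc2ccccc2)cc1OCc1ccccc1
A3 | alternative 1 | 1-(benzyloxy)-4-[(4-bromophenoxy)ethynyl]benzene | Brc1ccc(OC#Cc2ccc(OCc3ccccc3)cc2)cc1
A4 | alternative 2 | (Z)-2-(4-bromophenoxy)-1-[2-hydroxy-4,6-bis(methoxymethoxy)phenyl]-3-[4-(methoxymethoxy)phenyl]prop-2-en-1-one | COCOc1cc(OCOC)cc(O)c1C(=O)/C(Oc1ccc(Br)cc1)=C/c1ccc(OCOC)cc1
A5 | alternative 2 | (Z)-2-(4-bromophenoxy)-3-[4-(methoxymethoxy)phenyl]acrylic acid | OC(=O)/C(Oc1ccc(Br)cc1)=C/c1ccc(OCOC)cc1
A6 | alternative 2 | 3,5-bis(methoxymethoxy)-2-(trimethylsilyl)phenyl trifluoromethanesulfonate | COCOc1cc(OCOC)cc(OS(=O)(=O)C(F)(F)F)c1[Si](C)(C)C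
A7 | alternative 3 | (2S)-5-(tert-butyldimethylsilyloxy)-7-methoxy-2-[4-(tri-O-benzylkaempferol-3-yloxy)phenyl]chroman-4-one | COc1cc(O[Si](C)(C)C(C)(C)C)c2c(c1)O[C@H](c1ccc(Oc3c(-c4ccc(OCc5ccccc5)cc4)oc4cc(OCc5ccccc5)cc(OCc5ccccc5)c4c3=O)cc1)CC2=O
A8 | alternative 3 | 2-diazo-1-[2-(tert-butyldimethylsilyloxy)-4-methoxy-6-{[4-(tri-O-benzylkaempferol-3-yloxy)phenyl]methoxy}phenyl]ethan-1-one | [N-]=[N+]=CC(=O)c1c(O[Si](C)(C)C(C)(C)C)cc(OC)cc1OCc1ccc(Oc2c(-c3ccc(OCc4ccccc4)cc3)oc3cc(OCc4ccccc4)cc(OCc4ccccc4)c3c2=O)cc1
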